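Two questions stand on this flask, and I reckon both through c(nucleophile), the free nucleophile, so the examination begins with the runs.

| setting | green | ochre | flask |
|---|---|---|---|
| electrophile | 0.25 M (fed, over 2.0 h) | 0.25 M (fed, over 2.0 h) | 0.25 M (fed, over 2.0 h) |
| nucleophile | 0.25 M | 0.56 M | 0.375 M |
| remark | run made earlier | run made earlier |  |
| time |  |  | 3.0 h |

- green (time / h: electrophile / %, target / %): 0.167: 8.0, 2.0; 0.500: 22.9, 0; 0.833: 38.0, 4.9; 1.33: 57.6, 8.4; 2.00: 84.0, 16.6; 2.50: 78.0, 21.3
- ochre (time / h: electrophile / %, target / %): 0.200: 8.7, 1.7; 0.333: 14.0, 0; 0.500: 23.0, 3.4; 0.833: 37.2, 6.7; 1.33: 50.5, 15.8; 2.50: 56.4, 40.5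

(scatter of a reading: 1 percentage point)

- part of the electrophile that has reacted at 3.0 h
- share of the unused nucleophile that is free and not bound as protonated nucleophile, at 3.0 h

- the analysis behind the earlier runs scatters by 1 percentage point, standard deviation
- percentages count the whole charge, also what has not yet gone in
- the earlier runs do not show how much of nucleophile is bound; that part of a forecast is a guess

**How do you read a loss rate from a fed flask?** The electrophile arrives evenly, so after the feed the charge has a mean age, the time since the middle of the feed, and what remains, read as decayed over that age, gives at 2.50 h a loss rate of 0.166 h⁻¹ in green and 0.382 h⁻¹ in ochre.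

**Why do they differ?** Ochre holds more nucleophile and loses faster, so I reckon the loss of electrophile as pseudo-first-order, with c(nucleophile) held at its mean.

**Which c(nucleophile), the charged one?** No, since each electrophile that reacts takes one nucleophile and may bind a second as protonated nucleophile, and from no loss at the start to up to two per reacted electrophile at the end, I estimate the mean as the charge less the reacted electrophile counted once, 0.195 M in green and 0.451 M in ochre. Dividing gives 2.36 × 10⁻⁴ M⁻¹ s⁻¹ and 2.35 × 10⁻⁴ M⁻¹ s⁻¹, and I carry their mean, 2.36 × 10⁻⁴ M⁻¹ s⁻¹, as the nucleophile coefficient, the loss rate of electrophile per unit of mean free nucleophile.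

**And this flask?** Its mean age at 3.0 h is 2.00 h, so the charged 0.375 M gives 47.1% reacted, the depletion that implies gives 35.4%, and repeating gives 38.5%, then 37.7%, which I commit to.

**You assumed binding; how much is free?** The runs do not show it, but if every reacted electrophile binds a second nucleophile, the free share of the unused nucleophile is 66.5%, my full-binding figure.

The forecast said 37.5% and 70%, noting “Binding is assumed mostly complete”. The flask gives 36.7% and 74.1%, so my reckoning of the first stands a little high and the second lies above my full-binding figure.

    acid set free + target → side product (k = 0.00183 M⁻¹ s⁻¹)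
    electrophile + nucleophile → acid set free + target (k = 2.36 × 10⁻⁴ M⁻¹ s⁻¹)
    nucleophile + acid set free ⇌ protonated nucleophile, settled at all times (K = 27.9 M⁻¹)

With the coefficient 2.36 × 10⁻⁴ M⁻¹ s⁻¹, the flask's 36.7% at a mean age of 2.00 h stands for a mean free nucleophile of 0.269 M, lower than the 0.375 M charged, and that depletion is a part of the reason for the flask's pace, since without it the flask reaches 46.2%, while the feed and the time given are another part, with 46.6% for the whole charge at once and 96.0% at 30.0 h. The neighbour charged with 0.94 M of nucleophile, with the same feed and time, goes by the same passes to 79.7%, 71.5% and 72.5%, and the simulation gives it 68.9%.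

The readings are simulated for an exercise; scatter was added.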